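**Plan**

1. Retrosynthetic cuts: first the N1–CH3 bond and the ethyl cap on the C4 oxygen; then, in one operation, C2–C3 and C4–C4a of the hetero ring; last the N1–C2 amide bond.
2. Enabling feature: N1, C2 and the C15 chain, together with the benzo ring C4a–C8a, are the anilide of palmitic acid. C3–C4 with the C4 oxygen is a two-carbon alkoxyalkyne, and the free ortho CH of the anilide is the future C4a.
3. Forward: aniline 1 and hexadecanoyl chloride 2 give anilide 3. Tf2O activation and annulation with ethoxyacetylene 4, through nitrilium ion 5 and vinyl cation 6, build the pyridine ring (the only ring made) of 4-ethoxyquinoline 7.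
4. N-Methylation to quinolinium salt 8 and halide O-de-ethylation give quinolone 9, the target. Oxygen stays etherified until nitrogen carries its methyl group, so N- versus O-methylation never arises.
5. Stereochemistry: the target has no stereocentre, stereogenic axis or configured double bond. It is one achiral species, so "single enantiomer" is read as the structure as drawn and no step has to control configuration.

Key step: step 2

**Route**

Step 1
Reactants: 1 aniline; 2 hexadecanoyl chloride
Product: 3 N-phenylhexadecanamide
Conditions: Et3N (1.2 equiv), CH2Cl2, 0 °C → rt
Reagents that add atoms: none
Why: N-acylation of an aromatic amine by an acid chloride (Schotten–Baumann-type amide formation with triethylamine as HCl acceptor) should be fast and clean because aniline offers a single nucleophilic site and the saturated chain is inert.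

Step 2
Reactants: 3 N-phenylhexadecanamide; 4 ethoxyacetylene
Product: 7 4-ethoxy-2-pentadecylquinoline, via nitrilium triflate 5 (not isolated), via ethoxyvinyl cation triflate 6 (not isolated)
Conditions: Tf2O (1.1 equiv), 2-chloropyridine (1.2 equiv), CH2Cl2, −78 → 0 °C; then 4 (2 equiv, solution in hexanes), 0 °C → rt
Reagents that add atoms: trifluoromethanesulfonic anhydride, O=S(=O)(C(F)(F)F)OS(=O)(=O)C(F)(F)F (supplies only the triflate counter-ion of 5 and 6; none of its atoms remain in 7)
Why: Tf2O O-sulfonylates the secondary amide and, buffered by the weakly basic, non-nucleophilic 2-chloropyridine, the imidoyl triflate ionises to the N-phenylnitrilium ion 5. The unsubstituted alkyne carbon of 4, the nucleophilic end of the ynol ether, adds to the nitrilium carbon (C2–C3 bond) anti to the nitrogen lone pair, which places the oxygen-stabilised vinyl cation 6 on the same side of the C=N bond as the N-phenyl ring. The pyridine ring then closes at C4–C4a by attack of the aryl ortho carbon on the sp cation, a 6-endo-dig Friedel–Crafts closure that can equally be read as a 6π-electrocyclisation of the 1-azatriene cation, and proton loss aromatises the ring to the quinoline. The closest known reaction type is the one-flask quinoline and pyridine synthesis by Tf2O/2-halopyridine activation of N-aryl or N-vinyl amides and annulation with alkynes, ynamides and enol ethers. No stereocentre is formed; the selectivity that matters is the orientation of alkyne addition, and the polarisation of the ynol ether secures it, because only bonding through the CH terminus gives a cation stabilised by the ethoxy oxygen, so oxygen ends at C4. The two ortho positions of the unsubstituted phenyl ring are equivalent, and the weak base should keep the α-CH2 nitrilium ion from being deprotonated to a ketenimine.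

Step 3
Reactants: 7 4-ethoxy-2-pentadecylquinoline
Product: 8 4-ethoxy-1-methyl-2-pentadecylquinolinium triflate
Conditions: MeOTf (1.3 equiv), CH2Cl2, 0 °C → rt; evaporate, triturate with pentane
Reagents that add atoms: methyl trifluoromethanesulfonate, COS(=O)(=O)C(F)(F)F
Why: N-quaternisation (Menshutkin reaction) with the powerful, halide-free methyl triflate should overcome the flanking C2 chain and C8–H because the 4-ethoxy group makes the ring nitrogen a vinylogous imidate nitrogen of raised nucleophilicity, and with oxygen capped as an ether nitrogen is the only site that can be methylated.

Step 4
Reactants: 8 4-ethoxy-1-methyl-2-pentadecylquinolinium triflate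
Product: 9 1-methyl-2-pentadecyl-4(1H)-quinolone
Conditions: LiCl (5 equiv), DMF, 120 °C, slow N2 sweep
Reagents that add atoms: none
Why: Chloride attacks the O–CH2 carbon of the vinylogous imidate salt in an SN2 O-dealkylation (the reaction behind the classical thermal isomerisation of 4-alkoxyquinoline N-methyl halide salts to N-methyl-4-quinolones), the neutral 4-quinolone being an excellent leaving group and the volatile chloroethane leaving the mixture so that the cleavage is irreversible.

**Compound list**

1 | aniline | Nc1ccccc1 | starting material
2 | hexadecanoyl chloride (palmitoyl chloride) | CCCCCCCCCCCCCCCC(=O)Cl | starting material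
3 | N-phenylhexadecanamide | CCCCCCCCCCCCCCCC(=O)Nc1ccccc1 | intermediate
4 | ethoxyacetylene (ethyl ethynyl ether) | C#COCC | starting material
5 | N-phenylhexadecanenitrilium trifluoromethanesulfonate (C15H31–C≡N+–Ph, triflate counter-ion) | CCCCCCCCCCCCCCCC#[N+]c1ccccc1.[O-]S(=O)(=O)C(F)(F)F | intermediate
6 | 4-ethoxy-2-pentadecyl-1-phenyl-1-azabuta-1,3-dien-4-ylium trifluoromethanesulfonate, C=N bond Z (N-phenyl cis to C3), drawn as its ketene-oxonium form | CCCCCCCCCCCCCCC/C(=N/c1ccccc1)C=C=[O+]CC.[O-]S(=O)(=O)C(F)(F)F | intermediate
7 | 4-ethoxy-2-pentadecylquinoline | CCCCCCCCCCCCCCCc1cc(OCC)c2ccccc2n1 | intermediate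
8 | 4-ethoxy-1-methyl-2-pentadecylquinolinium trifluoromethanesulfonate | CCCCCCCCCCCCCCCc1cc(OCC)c2ccccc2[n+]1C.[O-]S(=O)(=O)C(F)(F)F | intermediate
9 | 1-methyl-2-pentadecyl-4(1H)-quinolone | CCCCCCCCCCCCCCCc1cc(=O)c2ccccc2n1C | target

**Step count**

Total steps: 4. Longest linear sequence: 4 steps (1 or 2 → 3 → 7 → 8 → 9).

**Steps most likely to fail**

Step 2 (annulation). Three processes could lower the outcome:
- the acid-sensitive ynol ether is protonated and oligomerised by pyridinium triflate before it reaches the nitrilium ion;
- the α-CH2 nitrilium ion tautomerises to a ketenimine;
- triflate captures the vinyl cation before the arene closes the ring.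

The fallback drops the amide activation and builds the hetero ring by C3–C4 acylation followed by N1–C2 condensation. It sets out from 2. Iron-catalysed coupling with methylmagnesium bromide (Fe(acac)3 cat., THF, −78 °C) should give heptadecan-2-one F1. Its kinetic lithium enolate (LDA, 2.2 equiv, THF, −78 °C) is C-acylated at the methyl side by N-methylisatoic anhydride with loss of carbon dioxide. This gives 1-[2-(methylamino)phenyl]octadecane-1,3-dione F2. On warming or brief acid treatment the methylamino group condenses with the alkyl ketone and water is lost, which is the established isatoic-anhydride/ketone-enolate quinolone synthesis. The fallback comes back to the route at 9.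

Step 4 (O-de-ethylation). SN2 attack at the ethyl carbon may be sluggish, and chloride may instead remove the N-methyl group and return 7. The fallback changes the bond that is broken from O–CH2 to C4–O. It sets out from 8. Aqueous NaOH in ethanol at about 70 °C should add hydroxide at C4 of the quinolinium ring and expel ethoxide by addition–elimination, as in the alkaline hydrolysis of 4-alkoxy- and 4-halo-N-alkylquinolinium and pyridinium salts. Reversible deprotonation of the C2 α-CH2 group is expected to be harmless. The fallback comes back at 9, and no compound outside the compound list is formed (F0).

Step 3 (N-methylation). Quaternisation may stay incomplete because the nitrogen is shielded by the C2 chain and C8–H. The fallback reverses the order of unmasking and methylation. It sets out from 7. Ether cleavage with 48% HBr in acetic acid at reflux should give 2-pentadecylquinolin-4(1H)-one F3. Deprotonation with NaH in DMF at 0 °C gives the far more nucleophilic quinolone anion, and methyl iodide then methylates it. N-Methylation is the known main course for 2-alkyl-4-quinolones under these conditions. Any O-methyl isomer would have to be removed by chromatography, which is the price of this fallback. It comes back at 9.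

**Further compounds**

F1 | step 2 | heptadecan-2-one | CCCCCCCCCCCCCCCC(C)=O
F2 | step 2 | 1-[2-(methylamino)phenyl]octadecane-1,3-dione | CCCCCCCCCCCCCCCC(=O)CC(=O)c1ccccc1NC
F0 | step 4 | none | none
F3 | step 3 | 2-pentadecylquinolin-4(1H)-one | CCCCCCCCCCCCCCCc1cc(=O)c2ccccc2[nH]1
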